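The pitfall in this flask was to argue from the equivalents of scavenger, when the delta and gamma runs, at 1.3 equiv and 3.1 equiv, read 30.3% and 30.7% of starting material at 5.00 h, with a scatter of 1 percentage point. So I counted turnovers instead.

| setting | delta | gamma | noon | spring | summer |
|---|---|---|---|---|---|
| starting material | 10 mM | 10 mM | 10 mM | 10 mM | 10 mM |
| second substrate | 4 equiv (fed, over 4.0 h) | 4 equiv (fed, over 4.0 h) | 4.00 equiv (fed, over 4.0 h) | 4.00 equiv (fed, over 4.0 h) | 4.00 equiv (fed, over 4.0 h) |
| scavenger | 1.3 equiv | 3.1 equiv | 1.00 equiv | 1.50 equiv | 2.20 equiv |
| free enzyme | 0.1 mol% | 0.1 mol% | 0.1 mol% | 0.1 mol% | 0.1 mol% |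
| remark | run made earlier | run made earlier |  |  |  |
| time |  |  | 10 h | 10 h | 10 h |

| run | time / h | starting material / % | target / % |
|---|---|---|---|
| delta | 0.417 | 97.8 | 0.9 |
| delta | 1.33 | 88.2 | 10.2 |
| delta | 2.50 | 70.5 | 28.4 |
| delta | 4.00 | 45.8 | 54.1 |
| delta | 5.00 | 30.3 | 69.6 |
| gamma | 0.417 | 99.0 | 2.1 |
| gamma | 0.833 | 94.9 | 5.7 |
| gamma | 1.33 | 89.2 | 10.4 |
| gamma | 2.50 | 71.2 | 27.4 |
| gamma | 5.00 | 30.7 | 68.1 |

(scatter of a reading: 1 percentage point)



- part of the starting material that has reacted at the end, noon
- part of the starting material that has reacted at the end, spring
- part of the starting material that has reacted at the end, summer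
- what raising the equivalents of scavenger from its lowest to its highest value here does to the part of the starting material that has reacted (changes below 5 percentage points count as none) (no change / it rises / it falls)

At 0.1 mol%, each enzyme had to turn over 1000 times. I took the pace, meaning the starting material consumed per hour per enzyme charged (the turnover frequency), from delta between 2.50 h and 5.00 h: 161 /h. At 5.00 h, delta read 303 turnovers still to go.

My first extreme held that pace to the end, which put the last of delta's starting material at 6.88 h. My second let the starting material shrink by the same factor in each further stretch of 2.50 h, as if the pace followed it, which left 5.60% at 10 h. I expected the real flask between them, as an estimate and not a bound. Delta's pace read 151 /h early and 155 /h late, although the starting material had fallen, and these readings favoured the first extreme. But I could not expect that pace to last as the starting material thinned.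

The forecast said 96% for noon, 98% for spring, 98% for summer and no change, on the ground that “all runs should be essentially finished by 10 h, with excess second substrate present”.

The flasks gave 98.8%, 99.0% and 99.1%, with no change (a change of 0.26 points), so the forecast stood within its tolerance.

    scavenger + first product → scavenged by-product (k = 68.0 /M/min)
    first complex ⇌ loaded enzyme + first product (K = 0.0290 M, k = 37.0 /min)
    starting material + free enzyme ⇌ first complex (K = 43.0 /M, k = 38000 /M/min)
    second complex → free enzyme + target (k = 11.0 /min)
    starting material + first product ⇌ idle adduct, settled at all times (K = 620 /M)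
    second substrate + loaded enzyme ⇌ second complex (K = 33.0 /M, k = 1700 /M/min)

In noon at 4.00 h, with 44.5% of the starting material left, 40.9% of the catalyst was free enzyme and the rest was in the cycle; at 10.0 h, with 1.17% left, free enzyme stood at 96.1%. Summer's answer moved by 5 points once the enzyme was cut to 0.074 mol%, where 1351 turnovers were asked, still fewer than the 1610 that the pace, if held for the whole 10 h, would give.

With summer's charges but 0.025 mol% of free enzyme, 4000 turnovers were asked, and the same 1610 would cover 40.2% of the starting material. That flask reached 44.8% reacted, with 55.2% of the starting material left.

All runs come from a simulation from invented constants; noise was put on by code.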